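A direct plan would tell the two phenols of methyl orsellinate apart by benzylation and O-methylation and cleave the methyl ester to acid A1.
It would join A1 to a second methyl orsellinate through a mixed trifluoroacetic anhydride, remove the benzyl group to give didepside phenol A2, and esterify A2 with but-2-ynoic acid to ynoate A3.
It would then build ring C last, by Diels–Alder reaction of A3 with silyloxydiene A4 and aromatisation.
The weakest step would be this closing cycloaddition: aryl alkynoates are untested in it, it would need 120 °C and a threefold excess of a labile ketene acetal on the most advanced intermediate, and nothing in A3 secures the orientation of addition or the direction of aromatisation (loss of methanol against loss of silanol).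
The second would be the carbodiimide esterification to A3: an aryl ynoate is an activated ester and a Michael acceptor, made beside a nucleophilic amine catalyst and a free phenol and then carried through silylation and heating.
The third would be the series benzylation, methylation, hydroxide cleavage and hydrogenolysis: four operations that add no skeletal complexity, one of them a forcing hydrolysis (KOH, DMSO, 90 °C) of a di-ortho-substituted ester.

**Plan of the new route**
Cuts, in retrosynthetic order: the acyl C–O bond from ring B to ring A (made last); the acyl C–O bond from ring C to ring B, made through an α-oxoketene while ring C is still a cyclohex-3-en-2-one; then C1–C6 and C3–C4 of ring C (Michael addition and Dieckmann closure).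
Enabling feature: in ring C the carboxyl carbon C1 lies between C2 (OH) and C6 (CH3), with OCH3 on C4. In the 1,6-dihydro form C1 is the sp3 α-carbon of a β-keto ester, the C2 ketone is the later OH and the C4 enol ether the later OCH3. The hindered ester therefore forms by ester exchange through a ketene, and OH and OCH3 are never told apart on an arene.
Ring order: the carbocycle of ring C is closed first; ring B is bought, and its C4 oxygen enters by C–H borylation and oxidation at the only unhindered C–H; ring C is aromatised on ring B; ring A is joined last.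
No alkynoate, cycloaddition, benzyl ether or hydroxide ester cleavage occurs. The one protecting group is a tert-butyl ester, removed by acid in the flask of the last step.

Key step: step 5

Remark: the target is achiral. The cyclohexenone intermediates 7–13 are racemic and partly enolised; their stereocentres at C1 and C6 become sp2 in step 6 and are of no consequence.

**Step 1**
Reactants: 1 2-methoxy-6-methylbenzoic acid
Product: 2 tert-butyl 2-methoxy-6-methylbenzoate
Conditions: t-BuOC(=NH)CCl3 (2 equiv), BF3·OEt2 (5 mol %), cyclohexane/CH2Cl2 (2:1), 23 °C, 16 h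
Reagents that add atoms: tert-butyl 2,2,2-trichloroacetimidate, CC(C)(C)OC(=N)C(Cl)(Cl)Cl
Why: Alkylative esterification by the trichloroacetimidate method; the carboxylate captures the tert-butyl cation, so the di-ortho-substituted carbonyl carbon is never attacked.

**Step 2**
Reactants: 2 tert-butyl 2-methoxy-6-methylbenzoate
Product: 4 tert-butyl 4-hydroxy-2-methoxy-6-methylbenzoate, via aryl boronate 3 (not isolated)
Conditions: [Ir(OMe)(cod)]2 (1.5 mol %), 4,4'-di-tert-butyl-2,2'-bipyridine (3 mol %), B2pin2 (1.0 equiv), THF, 80 °C, 16 h; then acetone, aq. KHSO5 (Oxone, 1.1 equiv), 23 °C, 15 min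
Reagents that add atoms: potassium peroxymonosulfate (KHSO5, as Oxone), [K+].[O-]S(=O)(=O)OO
Why: Sterically governed iridium-catalysed aromatic C–H borylation followed by boronate oxidation; C4–H is the only ring hydrogen without an ortho substituent (C3–H lies beside OCH3, C5–H beside CH3), so boron and then hydroxyl enter para to the ester.

**Step 3**
Reactants: 5 tert-butyl 3-oxobutanoate; 6 methyl (2E)-but-2-enoate (1.05 equiv)
Product: 8 tert-butyl 6-methyl-2,4-dioxocyclohexane-1-carboxylate, via Michael adduct 7 (not isolated)
Conditions: t-BuOK (1.1 equiv), t-BuOH, 23 → 82 °C, 6 h; then cold 1 M HCl to pH 3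
Reagents that add atoms: none
Why: Michael addition of the acetoacetate anion to the crotonate (C1–C6) followed by Dieckmann closure of the methyl ketone onto the methyl ester (C3–C4, six-membered ring); only the methyl ester is attacked, so the tert-butyl ester stays, and the two racemic stereocentres vanish later.

**Step 4**
Reactants: 8 tert-butyl 6-methyl-2,4-dioxocyclohexane-1-carboxylate
Product: 9 tert-butyl 4-methoxy-6-methyl-2-oxocyclohex-3-ene-1-carboxylate
Conditions: HC(OMe)3 (2 equiv), MeOH, TsOH·H2O (2 mol %), 23 °C, 12 h; Et3N quench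
Reagents that add atoms: trimethyl orthoformate, COC(OC)OC; methanol, CO
Why: Acid-catalysed enol ether formation of a cyclic 1,3-dione under equilibrating conditions; the methoxy group should settle on C4, remote from the ester, leaving C2=O in the β-keto ester, which fixes OCH3 at C4 and the later OH at C2 of ring C.

**Step 5**
Reactants: 9 tert-butyl 4-methoxy-6-methyl-2-oxocyclohex-3-ene-1-carboxylate (1.4 equiv); 4 tert-butyl 4-hydroxy-2-methoxy-6-methylbenzoate
Product: 11 tert-butyl 2-methoxy-4-{[(4-methoxy-6-methyl-2-oxocyclohex-3-en-1-yl)carbonyl]oxy}-6-methylbenzoate, via α-oxoketene 10 (not isolated)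
Conditions: xylenes, 135 °C, N2 sweep with slow distillation of t-BuOH, 6 h
Reagents that add atoms: none
Why: On heating, the tert-butyl β-keto ester 9 should lose tert-butanol through its enol in a six-membered transition state to give the α-oxoketene 10, whose sp carbon is unhindered, and phenol 4 adds to it to give the aryl β-keto ester 11. The closest known reaction type is the thermal ester exchange of tert-butyl β-keto esters and dioxinones with alcohols and phenols through acylketenes. No ring is closed and no lasting stereocentre is made, since C1 epimerises through the enol and C1 and C6 become sp2 in the next step. The selectivity needed is exchange of only one of the two tert-butyl esters at a single oxygen: only 9 has the β-keto group that allows ketene formation, the tert-butyl benzoate of 4 cannot fragment this way, and 4 has one hydroxyl. Removal of tert-butanol drives the equilibrium to the aryl ester, so the di-ortho-substituted depside ester forms without any attack on a hindered aryl carbonyl.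

**Step 6**
Reactants: 11 tert-butyl 2-methoxy-4-{[(4-methoxy-6-methyl-2-oxocyclohex-3-en-1-yl)carbonyl]oxy}-6-methylbenzoate
Product: 14 tert-butyl 4-[(2-hydroxy-4-methoxy-6-methylbenzoyl)oxy]-2-methoxy-6-methylbenzoate, via selenide 12 (not isolated), via selenoxide 13 (not isolated)
Conditions: PhSeCl (1.1 equiv), pyridine (1.2 equiv), CH2Cl2, 0 °C, 1 h; then 30% aq. H2O2 (3 equiv), 0 → 23 °C, 1 h
Reagents that add atoms: none
Why: α-Selenenylation of the β-keto ester at C1 and selenoxide syn-elimination (Reich–Sharpless dehydrogenation of β-dicarbonyl compounds); selenium should enter trans to the C6 methyl and hence cis to C6–H, elimination toward C6 gives a 4H-cyclohexa-2,5-dienone that tautomerises to the phenol, with C2=O becoming the chelated OH and the C4 enol ether the OCH3.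

**Step 7**
Reactants: 14 tert-butyl 4-[(2-hydroxy-4-methoxy-6-methylbenzoyl)oxy]-2-methoxy-6-methylbenzoate; 15 methyl 2,4-dihydroxy-6-methylbenzoate (methyl orsellinate, 1.2 equiv)
Product: 18 methyl 2-hydroxy-4-({4-[(2-hydroxy-4-methoxy-6-methylbenzoyl)oxy]-2-methoxy-6-methylbenzoyl}oxy)-6-methylbenzoate, via carboxylic acid 16 (not isolated), via mixed trifluoroacetic anhydride 17 (not isolated)
Conditions: CF3CO2H/CH2Cl2 (1:4), 0 → 23 °C, 2 h; evaporate from PhMe; then 15, (CF3CO)2O (4 equiv), PhMe, 23 °C, 4 h; aq. NaHCO3 work-up
Reagents that add atoms: none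
Why: Acidolysis of the tert-butyl ester (loss of 2-methylpropene) and mixed-anhydride esterification with trifluoroacetic anhydride, the classical depside coupling; the acylium-like anhydride acylates the unchelated 4-OH of methyl orsellinate, while the chelated 2-OH groups of rings A and C are far less nucleophilic and any trifluoroacetate on them is cleaved in the bicarbonate work-up.

**Compound list**
1 | 2-methoxy-6-methylbenzoic acid | COc1cccc(C)c1C(=O)O | starting material
2 | tert-butyl 2-methoxy-6-methylbenzoate | COc1cccc(C)c1C(=O)OC(C)(C)C | intermediate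
3 | tert-butyl 2-methoxy-6-methyl-4-(4,4,5,5-tetramethyl-1,3,2-dioxaborolan-2-yl)benzoate (not isolated) | COc1cc(B2OC(C)(C)C(C)(C)O2)cc(C)c1C(=O)OC(C)(C)C | intermediate
4 | tert-butyl 4-hydroxy-2-methoxy-6-methylbenzoate | COc1cc(O)cc(C)c1C(=O)OC(C)(C)C | intermediate
5 | tert-butyl 3-oxobutanoate | CC(=O)CC(=O)OC(C)(C)C | starting material
6 | methyl (2E)-but-2-enoate | C/C=C/C(=O)OC | starting material
7 | 1-tert-butyl 5-methyl 2-acetyl-3-methylpentanedioate (racemic diastereomers; not isolated) | CC(=O)C(C(C)CC(=O)OC)C(=O)OC(C)(C)C | intermediate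
8 | tert-butyl 6-methyl-2,4-dioxocyclohexane-1-carboxylate (racemic, enolised) | CC1CC(=O)CC(=O)C1C(=O)OC(C)(C)C | intermediate
9 | tert-butyl 4-methoxy-6-methyl-2-oxocyclohex-3-ene-1-carboxylate (racemic) | COC1=CC(=O)C(C(=O)OC(C)(C)C)C(C)C1 | intermediate
10 | 3-methoxy-5-methyl-6-(oxomethylidene)cyclohex-2-en-1-one (racemic; not isolated) | COC1=CC(=O)C(=C=O)C(C)C1 | intermediate
11 | tert-butyl 2-methoxy-4-{[(4-methoxy-6-methyl-2-oxocyclohex-3-en-1-yl)carbonyl]oxy}-6-methylbenzoate (racemic, C1 epimerisable) | COC1=CC(=O)C(C(=O)Oc2cc(C)c(C(=O)OC(C)(C)C)c(OC)c2)C(C)C1 | intermediate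
12 | tert-butyl 2-methoxy-4-({[4-methoxy-6-methyl-2-oxo-1-(phenylselanyl)cyclohex-3-en-1-yl]carbonyl}oxy)-6-methylbenzoate (racemic; not isolated) | COC1=CC(=O)C([Se]c2ccccc2)(C(=O)Oc2cc(C)c(C(=O)OC(C)(C)C)c(OC)c2)C(C)C1 | intermediate
13 | tert-butyl 2-methoxy-4-({[4-methoxy-6-methyl-2-oxo-1-(phenylseleninyl)cyclohex-3-en-1-yl]carbonyl}oxy)-6-methylbenzoate (not isolated) | COC1=CC(=O)C([Se](=O)c2ccccc2)(C(=O)Oc2cc(C)c(C(=O)OC(C)(C)C)c(OC)c2)C(C)C1 | intermediate
14 | tert-butyl 4-[(2-hydroxy-4-methoxy-6-methylbenzoyl)oxy]-2-methoxy-6-methylbenzoate | COc1cc(C)c(C(=O)Oc2cc(C)c(C(=O)OC(C)(C)C)c(OC)c2)c(O)c1 | intermediate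
15 | methyl 2,4-dihydroxy-6-methylbenzoate (methyl orsellinate) | COC(=O)c1c(C)cc(O)cc1O | starting material
16 | 4-[(2-hydroxy-4-methoxy-6-methylbenzoyl)oxy]-2-methoxy-6-methylbenzoic acid (not isolated) | COc1cc(C)c(C(=O)Oc2cc(C)c(C(=O)O)c(OC)c2)c(O)c1 | intermediate
17 | 4-[(2-hydroxy-4-methoxy-6-methylbenzoyl)oxy]-2-methoxy-6-methylbenzoic trifluoroacetic anhydride (not isolated) | COc1cc(C)c(C(=O)Oc2cc(C)c(C(=O)OC(=O)C(F)(F)F)c(OC)c2)c(O)c1 | intermediate
18 | methyl 2-hydroxy-4-({4-[(2-hydroxy-4-methoxy-6-methylbenzoyl)oxy]-2-methoxy-6-methylbenzoyl}oxy)-6-methylbenzoate (CNP0357736.0, achiral) | COC(=O)c1c(C)cc(OC(=O)c2c(C)cc(OC(=O)c3c(C)cc(OC)cc3O)cc2OC)cc1O | target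

**Count and risks**
Total steps: 7. Longest linear sequence: 5 steps (3, 4, 5, 6, 7 from tert-butyl 3-oxobutanoate; equally 1, 2, 5, 6, 7 from acid 1).

Steps most likely to fail:

1. Step 5. The α-substituted, vinylogous β-keto ester may fragment to the ketene too slowly, so that loss of 2-methylpropene with decarboxylation, or dimerisation of the ketene, takes over. The fallback aromatises before coupling and joins through the free acid. It sets out from 9 and 4: selenenylation and selenoxide elimination of 9 (as in step 6) should give tert-butyl 2-hydroxy-4-methoxy-6-methylbenzoate F1; CF3CO2H in CH2Cl2 would free 2-hydroxy-4-methoxy-6-methylbenzoic acid F2; carbodiimide esterification of F2 with phenol 4 (N,N'-dicyclohexylcarbodiimide, catalytic 4-(dimethylamino)pyridine, CH2Cl2) comes back to the route at 14.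

2. Step 6. Selenium may be delivered to the enol ether carbon C3 instead of C1, or cis to the C6 methyl so that no syn hydrogen is available, or the electron-rich phenol may be over-oxidised by peroxide. The fallback avoids any oxidation on the depside and brings ring C in at the arene level as a photochemical ketene source. It sets out from 4: commercial 2,4-dihydroxy-6-methylbenzoic acid (OC(=O)c1c(C)cc(O)cc1O) with acetone, (CF3CO)2O and CF3CO2H should give 7-hydroxy-2,2,5-trimethyl-4H-1,3-benzodioxin-4-one F3; MeI and K2CO3 in acetone would methylate the only free hydroxyl to 7-methoxy-2,2,5-trimethyl-4H-1,3-benzodioxin-4-one F4; irradiation of F4 at 300 nm in CH2Cl2 with phenol 4 should release the o-quinone ketene, which 4 traps, and the route is rejoined at 14.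

3. Step 7. The acylium-like anhydride may acylate an electron-rich ring (Friedel–Crafts) or a chelated hydroxyl, or acyl exchange may occur at the existing depside bond under acid. The fallback forms the aryl C–O bond instead of the acyl C–O bond. It sets out from 14, cleaved with CF3CO2H to acid 16, which is then isolated. Methyl 2-hydroxy-6-methylbenzoate (COC(=O)c1c(C)cccc1O) is borylated at its only unhindered C–H under the conditions of step 2 to methyl 2-hydroxy-6-methyl-4-(4,4,5,5-tetramethyl-1,3,2-dioxaborolan-2-yl)benzoate F5; NaIO4 and aqueous NH4OAc in acetone should give [3-hydroxy-4-(methoxycarbonyl)-5-methylphenyl]boronic acid F6; copper-mediated O-arylation of acid 16 with F6 (Cu(OTf)2, urea, EtOAc, 60 °C, air) comes back to the route at the target 18.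

**Further compounds**
F1 | step 5 | tert-butyl 2-hydroxy-4-methoxy-6-methylbenzoate | COc1cc(C)c(C(=O)OC(C)(C)C)c(O)c1
F2 | step 5 | 2-hydroxy-4-methoxy-6-methylbenzoic acid | COc1cc(C)c(C(=O)O)c(O)c1
F3 | step 6 | 7-hydroxy-2,2,5-trimethyl-4H-1,3-benzodioxin-4-one | Cc1cc(O)cc2OC(C)(C)OC(=O)c12
F4 | step 6 | 7-methoxy-2,2,5-trimethyl-4H-1,3-benzodioxin-4-one | COc1cc(C)c2C(=O)OC(C)(C)Oc2c1
F5 | step 7 | methyl 2-hydroxy-6-methyl-4-(4,4,5,5-tetramethyl-1,3,2-dioxaborolan-2-yl)benzoate | COC(=O)c1c(C)cc(B2OC(C)(C)C(C)(C)O2)cc1O
F6 | step 7 | [3-hydroxy-4-(methoxycarbonyl)-5-methylphenyl]boronic acid | COC(=O)c1c(C)cc(B(O)O)cc1O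
A1 | direct plan | 4-(benzyloxy)-2-methoxy-6-methylbenzoic acid | OC(=O)c1c(C)cc(OCc2ccccc2)cc1OC
A2 | direct plan | methyl 2-hydroxy-4-[(4-hydroxy-2-methoxy-6-methylbenzoyl)oxy]-6-methylbenzoate | COC(=O)c1c(C)cc(OC(=O)c2c(C)cc(O)cc2OC)cc1O
A3 | direct plan | methyl 4-{[4-(but-2-ynoyloxy)-2-methoxy-6-methylbenzoyl]oxy}-2-hydroxy-6-methylbenzoate | COC(=O)c1c(C)cc(OC(=O)c2c(C)cc(OC(=O)C#CC)cc2OC)cc1O
A4 | direct plan | (1E)-1,3-dimethoxy-1-(trimethylsilyloxy)buta-1,3-diene | C=C(OC)/C=C(\OC)O[Si](C)(C)C
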